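**Plan**

1. Germacrane numbering is used throughout: ring C1–C10, C6 the carbinol carbon next to C7, C7 carrying the isopropenyl group C11(=C12)C13, and C14/C15 the methyls on C10/C4. The retrosynthesis cuts C8–O (SN2 on an 8-bromo-9-ketone), then the C3–O and C6–O ester bonds, then the ring bond C6–C7, then C7=C11, C8–C9, C1=C10 and C2–C3 of an open C6→C12 chain.
2. Enabling feature: C6(O)–C7–C11(=C12) in the ten-membered ring is a homoallylic alcohol, the retron of an allylmetal addition with allylic transposition. C6 (aldehyde) and C12 (allylic chloride) are both electrophilic and are joined after polarity reversal at chromium; C6–C7 is also the bond that farnesyl-type biosynthesis closes.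
3. Forward: 3-methylbutenolide (C3–C6, C15) → allylation (C2, C1) → Still–Gennari olefination (C10, C14, C9) → allylation (C8, C7) → cross-metathesis (C11–C13). The ring is closed last (step 14); esters, the C9 ketone and the C8 ester follow.
4. Stereochemistry: C3 by asymmetric allylboration; C4/C5 by C3–OH-directed epoxidation (A1,3 strain, threo); C1/C10 by Sharpless epoxidation with L-(+)-diethyl tartrate; C6/C7 in the ring closure (Felkin–Anh at C5, chair transition state); C8 by bromination trans to the isopropenyl group followed by SN2 inversion. Both epoxides are cis because both alkenes are made Z (lactone ring, Still–Gennari).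
5. Helpers: C9 is carried as the PMB ether of a sacrificial (9S) carbinol (removed and oxidised in steps 17–18); C8 stays CH2 through the cyclisation; the primary triethylsilyl ether on C6 is the masked aldehyde.

Key step: step 14

Remark: intermediates carry the target's spatial arrangement at every centre already set (defined by the SMILES; CIP letters are given only where worked out), and the cross-metathesis product 16 is drawn as its E isomer, any Z isomer being carried along because both give the same allylchromium species.

**Route**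

Step 1
Reactants: 1 3-methylfuran-2(5H)-one
Product: 2 3-methyl-2,5-dihydrofuran-2-ol
Conditions: iBu2AlH (1.05 equiv), CH2Cl2, −78 °C; aqueous potassium sodium tartrate; crude lactol used at once
Reagents that add atoms: none
Why: Partial reduction of an unsaturated γ-lactone to its lactol with one equivalent of iBu2AlH at low temperature (the aluminium hemiacetal survives until work-up); the ring holds the future C4=C5 bond in the Z geometry and no stereocentre of the target is set.

Step 2
Reactants: 2 3-methyl-2,5-dihydrofuran-2-ol; 3 (−)-B-allyldiisopinocampheylborane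
Product: 4 (2Z,4S)-3-methylhepta-2,6-diene-1,4-diol
Conditions: 3 (2.2 equiv), Et2O, −78 °C to 0 °C; then ethanolamine, 25 °C
Reagents that add atoms: none
Why: Asymmetric allylboration of the hydroxy-enal tautomer of the lactol through a six-membered chair transition state, in which the isopinocampheyl groups of the reagent made from (+)-α-pinene direct the allyl group to the aldehyde face that gives the (S)-carbinol (C3 of the target), the new C2–C3 bond bringing in C2 and C1.

Step 3
Reactants: 4 (2Z,4S)-3-methylhepta-2,6-diene-1,4-diol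
Product: 5 [(2S,3R)-3-[(1S)-1-hydroxybut-3-en-1-yl]-3-methyloxiran-2-yl]methanol
Conditions: mCPBA (1.1 equiv), NaHCO3, CH2Cl2, −20 °C to 0 °C
Reagents that add atoms: 3-chloroperoxybenzoic acid, OOC(=O)c1cccc(Cl)c1
Why: Hydroxyl-directed peracid epoxidation of a Z-allylic alcohol, in which A1,3 strain with the cis CH2OH group holds H3 in the alkene plane so that the hydrogen-bonded peracid is delivered from the C3–OH face and should give the threo epoxy alcohol (C4 R, C5 S), a cis-epoxide because the alkene is Z, while the monosubstituted vinyl group is too electron-poor to compete.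

Step 4
Reactants: 5 [(2S,3R)-3-[(1S)-1-hydroxybut-3-en-1-yl]-3-methyloxiran-2-yl]methanol
Product: 6 bis(triethylsilyl) ether of 5
Conditions: Et3SiCl (2.5 equiv), imidazole, CH2Cl2, 0 °C to 25 °C
Reagents that add atoms: chlorotriethylsilane, CC[Si](Cl)(CC)CC
Why: Standard silyl ether formation on a primary and a secondary alcohol, which installs the C3 protecting group and the primary C6 triethylsilyl ether that later serves as the masked aldehyde.

Step 5
Reactants: 6 bis(triethylsilyl) ether of 5
Product: 7 3-(triethylsilyloxy)-3-[2-methyl-3-(triethylsilyloxymethyl)oxiran-2-yl]propanal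
Conditions: O3, CH2Cl2, −78 °C; then PPh3, −78 °C to 25 °C
Reagents that add atoms: ozone, [O-][O+]=O
Why: Ozonolysis with reductive work-up cleaves the only C=C bond and unmasks C1 as the aldehyde, the epoxide and the silyl ethers being inert to ozone.

Step 6
Reactants: 7 3-(triethylsilyloxy)-3-[2-methyl-3-(triethylsilyloxymethyl)oxiran-2-yl]propanal; 8 methyl 2-[bis(2,2,2-trifluoroethoxy)phosphoryl]propanoate
Product: 9 methyl (2Z)-2-methyl-5-(triethylsilyloxy)-5-[2-methyl-3-(triethylsilyloxymethyl)oxiran-2-yl]pent-2-enoate
Conditions: 8, KN(SiMe3)2, 18-crown-6, THF, −78 °C; then 7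
Reagents that add atoms: none
Why: Still–Gennari olefination, in which the trifluoroethyl phosphonate under dissociating conditions eliminates faster than the adducts equilibrate, should give the (Z)-2-methyl enoate and so place C2 and C9 cis on the C1=C10 bond.

Step 7
Reactants: 9 methyl (2Z)-2-methyl-5-(triethylsilyloxy)-5-[2-methyl-3-(triethylsilyloxymethyl)oxiran-2-yl]pent-2-enoate
Product: 10 (2Z)-2-methyl-5-(triethylsilyloxy)-5-[2-methyl-3-(triethylsilyloxymethyl)oxiran-2-yl]pent-2-en-1-ol
Conditions: iBu2AlH (2.5 equiv), CH2Cl2, −78 °C; aqueous potassium sodium tartrate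
Reagents that add atoms: none
Why: 1,2-Reduction of the conjugated ester with iBu2AlH gives the allylic alcohol without touching the epoxide, the silyl ethers or the alkene geometry.

Step 8
Reactants: 10 (2Z)-2-methyl-5-(triethylsilyloxy)-5-[2-methyl-3-(triethylsilyloxymethyl)oxiran-2-yl]pent-2-en-1-ol
Product: 11 [2-methyl-3-[2-(triethylsilyloxy)-2-[2-methyl-3-(triethylsilyloxymethyl)oxiran-2-yl]ethyl]oxiran-2-yl]methanol
Conditions: Ti(OiPr)4 (10 mol %), L-(+)-diethyl tartrate (12 mol %), tBuOOH, 4 Å molecular sieves, CH2Cl2, −20 °C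
Reagents that add atoms: tert-butyl hydroperoxide, CC(C)(C)OO
Why: Sharpless asymmetric epoxidation of the primary Z-allylic alcohol under reagent control, in which L-(+)-diethyl tartrate delivers oxygen to the face that gives the cis-epoxide with the target configuration at C1 and C10 (the sense that turns allyl alcohol into (S)-glycidol), only the allylic-alcohol alkene being oxidised.

Step 9
Reactants: 11 [2-methyl-3-[2-(triethylsilyloxy)-2-[2-methyl-3-(triethylsilyloxymethyl)oxiran-2-yl]ethyl]oxiran-2-yl]methanol
Product: 12 2-methyl-3-[2-(triethylsilyloxy)-2-[2-methyl-3-(triethylsilyloxymethyl)oxiran-2-yl]ethyl]oxirane-2-carbaldehyde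
Conditions: Dess–Martin periodinane, NaHCO3, CH2Cl2, 0 °C to 25 °C
Reagents that add atoms: none
Why: Dess–Martin oxidation of the primary alcohol under buffered conditions gives an aldehyde whose α-carbon is fully substituted and therefore cannot epimerise.

Step 10
Reactants: 12 2-methyl-3-[2-(triethylsilyloxy)-2-[2-methyl-3-(triethylsilyloxymethyl)oxiran-2-yl]ethyl]oxirane-2-carbaldehyde; 3 (−)-B-allyldiisopinocampheylborane
Product: 13 (9S)-homoallylic alcohol (C9 carbinol with CH2–CH=CH2 as C8 and C7)
Conditions: 3 (1.5 equiv), Et2O, −78 °C; then ethanolamine, 25 °C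
Reagents that add atoms: none
Why: Reagent-controlled asymmetric allylboration of the hindered epoxy aldehyde (chair transition state) forms C8–C9 and a uniform (9S) carbinol, a sacrificial centre that is oxidised to the ketone in step 18.

Step 11
Reactants: 13 (9S)-homoallylic alcohol
Product: 14 (9S)-4-methoxybenzyl ether of 13
Conditions: NaH, 4-methoxybenzyl chloride, Bu4NI (cat.), DMF, 0 °C to 25 °C
Reagents that add atoms: 4-methoxybenzyl chloride, COc1ccc(CCl)cc1
Why: Williamson etherification of the sodium alkoxide, in which Payne rearrangement is blocked because the neighbouring epoxide carbon C10 is fully substituted, masks C9 at the alcohol oxidation level for the reductive ring closure.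

Step 12
Reactants: 14 (9S)-4-methoxybenzyl ether of 13; 15 3-chloro-2-methylprop-1-ene
Product: 16 (7E)-allylic chloride (C7=C11 trisubstituted alkene with C12H2Cl and C13H3)
Conditions: 15 (10 equiv), RuCl2(H2IMes)(=CH-C6H4-2-OiPr) (second-generation Hoveyda–Grubbs catalyst, 5 mol %), CH2Cl2, 40 °C
Reagents that add atoms: none
Why: Olefin cross-metathesis of a terminal alkene with an excess of a 1,1-disubstituted partner installs C11–C13 and the allylic chloride in one step, the trisubstituted product being inert to further metathesis and its E/Z composition immaterial because both isomers give the same allylchromium species in step 14.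

Step 13
Reactants: 16 (7E)-allylic chloride
Product: 17 C6 aldehyde (open-chain cyclisation precursor)
Conditions: (COCl)2, DMSO, CH2Cl2, −78 °C to −40 °C; then Et3N, −78 °C to 0 °C
Reagents that add atoms: none
Why: Swern conditions convert a primary triethylsilyl ether directly into the aldehyde (chloride-assisted silyl cleavage at the activated sulfonium stage) while the more hindered secondary triethylsilyl ether, the PMB ether, both epoxides and the allylic chloride should remain untouched.

Step 14
Reactants: 17 C6 aldehyde (open-chain cyclisation precursor)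
Product: 19 (6S,7S,9S)-9-(4-methoxybenzyloxy)-3-(triethylsilyloxy)-1,10:4,5-diepoxygermacr-11-en-6-ol, via allylchromium dichloride 18 (not isolated)
Conditions: CrCl2 (8 equiv), THF–DMF 4:1, 25 °C, 17 added over 10 h to a final 0.003 M; aqueous work-up
Reagents that add atoms: none
Why: Two equivalents of divalent chromium reduce the allylic C12–Cl bond by successive single-electron transfers to the (E)-allylchromium dichloride 18 (trivalent chromium on C12), which turns an electrophilic allyl terminus into a nucleophile; its γ-carbon C7 then adds to the chromium-bound aldehyde carbon C6 through a six-membered chair transition state with allylic transposition, so that the C6–C7 bond, the C6 carbinol and the C11=C12 isopropenyl group arise together. The closest known reaction type is the intramolecular Nozaki–Hiyama–Kishi allylation, which has closed ten-membered germacrane and larger terpenoid carbocycles from formyl-substituted allylic halides. The ten-membered ring closes in a 10-exo-trig mode (C7 attacks the carbonyl carbon and the C=O bond stays outside the ring). C6 should be controlled by the adjacent epoxide centre C5, since in the Felkin–Anh (Cornforth) arrangement the C5–O bond lies anti to the incoming carbon and gives the 5,6-erythro (6S) alcohol; C7 should be controlled by the chair, in which the (E)-allyl unit places C8 and the aldehyde places C5 equatorial, giving the anti (crotylation sense) relationship, that is the C6 oxygen trans to the isopropenyl group on the ring (7S). The step needs γ- over α-attack (inherent to allylchromium reagents), aldehyde over epoxide and ether chemoselectivity (these reagents are weakly basic and aldehyde-selective, and C9 is kept as an ether because an epoxy ketone would be reduced by divalent chromium), and ring closure over oligomerisation, which slow addition at high dilution and the two cis-epoxides acting as turn elements should secure.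

Step 15
Reactants: 19 (6S,7S,9S)-9-(4-methoxybenzyloxy)-3-(triethylsilyloxy)-1,10:4,5-diepoxygermacr-11-en-6-ol
Product: 20 (9S)-9-(4-methoxybenzyloxy)-1,10:4,5-diepoxygermacr-11-ene-3,6-diol
Conditions: Bu4NF, AcOH (1:1), THF, 0 °C to 25 °C
Reagents that add atoms: none
Why: Buffered fluoride desilylation frees the C3 hydroxyl, the acetic acid keeping the C6 alkoxide from attacking the adjacent epoxide.

Step 16
Reactants: 20 (9S)-9-(4-methoxybenzyloxy)-1,10:4,5-diepoxygermacr-11-ene-3,6-diol; 21 angelic acid
Product: 22 (9S)-9-(4-methoxybenzyloxy)-1,10:4,5-diepoxygermacr-11-ene-3,6-diyl bis[(2Z)-2-methylbut-2-enoate]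
Conditions: 21 (5 equiv), 2,4,6-trichlorobenzoyl chloride, Et3N, toluene, 25 °C; then 20, 75 °C
Reagents that add atoms: none
Why: Yamaguchi esterification through the mixed 2,4,6-trichlorobenzoic anhydride acylates the two hindered secondary alcohols without a nucleophilic catalyst, conditions under which the Z (angelate) double bond should not isomerise to the E (tiglate) form.

Step 17
Reactants: 22 (9S)-9-(4-methoxybenzyloxy)-1,10:4,5-diepoxygermacr-11-ene-3,6-diyl bis[(2Z)-2-methylbut-2-enoate]
Product: 23 (9S)-9-hydroxy-1,10:4,5-diepoxygermacr-11-ene-3,6-diyl bis[(2Z)-2-methylbut-2-enoate]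
Conditions: DDQ, CH2Cl2–pH 7 phosphate buffer 10:1, 0 °C
Reagents that add atoms: none
Why: Oxidative cleavage of the electron-rich 4-methoxybenzyl ether by DDQ in wet solvent (hydride abstraction, then hydrolysis of the oxocarbenium ion) should leave the esters, the epoxides and the 1,1-disubstituted alkene intact.

Step 18
Reactants: 23 (9S)-9-hydroxy-1,10:4,5-diepoxygermacr-11-ene-3,6-diyl bis[(2Z)-2-methylbut-2-enoate]
Product: 24 9-oxo-1,10:4,5-diepoxygermacr-11-ene-3,6-diyl bis[(2Z)-2-methylbut-2-enoate]
Conditions: Dess–Martin periodinane, NaHCO3, CH2Cl2, 25 °C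
Reagents that add atoms: none
Why: Dess–Martin oxidation of the secondary alcohol to the ketone removes the sacrificial C9 stereocentre and creates the epoxy ketone.

Step 19
Reactants: 24 9-oxo-1,10:4,5-diepoxygermacr-11-ene-3,6-diyl bis[(2Z)-2-methylbut-2-enoate]
Product: 26 (8R)-8-bromo-9-oxo-1,10:4,5-diepoxygermacr-11-ene-3,6-diyl bis[(2Z)-2-methylbut-2-enoate], via trimethylsilyl enol ether 25 (not isolated)
Conditions: LiN(SiMe3)2, Me3SiCl, THF, −78 °C; then N-bromosuccinimide, THF, −78 °C
Reagents that add atoms: N-bromosuccinimide, BrN1C(=O)CCC1=O; chlorotrimethylsilane, C[Si](C)(C)Cl (silicon stays only in 25)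
Why: The ketone can enolise only towards C8 because C10 is fully substituted, so kinetic deprotonation with in situ silylation gives one silyl enol ether regiospecifically, and electrophilic bromination of it (α-halogenation of a silyl enol ether) should occur on the peripheral face of the ring, anti to the neighbouring C7 isopropenyl group, giving the 7,8-trans (8R) bromide.

Step 20
Reactants: 26 (8R)-8-bromo-9-oxo-1,10:4,5-diepoxygermacr-11-ene-3,6-diyl bis[(2Z)-2-methylbut-2-enoate]; 21 angelic acid
Product: 27 (1R,3S,4R,5S,6S,7S,8S,10R)-9-oxo-1,10:4,5-diepoxygermacr-11-ene-3,6,8-triyl tris[(2Z)-2-methylbut-2-enoate]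
Conditions: 21, Cs2CO3, DMF, 25 °C
Reagents that add atoms: none
Why: SN2 displacement of the activated α-keto bromide by the weakly basic carboxylate (nucleophilic substitution of an α-halo ketone) should proceed with inversion at C8, turning the 7,8-trans bromide into the 7,8-cis (8S) angelate of the target.

**Compound list**

1 | 3-methylfuran-2(5H)-one | CC1=CCOC1=O | starting material
2 | 3-methyl-2,5-dihydrofuran-2-ol (lactol, both hemiacetal epimers) | CC1=CCOC1O | intermediate
3 | (−)-B-allyldiisopinocampheylborane (from (+)-α-pinene) | C=CCB([C@@H]1C[C@@H]2C[C@H]([C@H]1C)C2(C)C)[C@@H]1C[C@@H]2C[C@H]([C@H]1C)C2(C)C | starting material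
4 | (2Z,4S)-3-methylhepta-2,6-diene-1,4-diol | C=CC[C@H](O)/C(C)=C\CO | intermediate
5 | [(2S,3R)-3-[(1S)-1-hydroxybut-3-en-1-yl]-3-methyloxiran-2-yl]methanol | C=CC[C@H](O)[C@@]1(C)O[C@H]1CO | intermediate
6 | bis(triethylsilyl) ether of 5 | C=CC[C@H](O[Si](CC)(CC)CC)[C@@]1(C)O[C@H]1CO[Si](CC)(CC)CC | intermediate
7 | 3-(triethylsilyloxy)-3-[2-methyl-3-(triethylsilyloxymethyl)oxiran-2-yl]propanal (C1 aldehyde) | O=CC[C@H](O[Si](CC)(CC)CC)[C@@]1(C)O[C@H]1CO[Si](CC)(CC)CC | intermediate
8 | methyl 2-[bis(2,2,2-trifluoroethoxy)phosphoryl]propanoate | COC(=O)C(C)P(=O)(OCC(F)(F)F)OCC(F)(F)F | starting material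
9 | methyl (2Z)-2-methyl-5-(triethylsilyloxy)-5-[2-methyl-3-(triethylsilyloxymethyl)oxiran-2-yl]pent-2-enoate | COC(=O)/C(C)=C\C[C@H](O[Si](CC)(CC)CC)[C@@]1(C)O[C@H]1CO[Si](CC)(CC)CC | intermediate
10 | (2Z)-2-methyl-5-(triethylsilyloxy)-5-[2-methyl-3-(triethylsilyloxymethyl)oxiran-2-yl]pent-2-en-1-ol | OC/C(C)=C\C[C@H](O[Si](CC)(CC)CC)[C@@]1(C)O[C@H]1CO[Si](CC)(CC)CC | intermediate
11 | [2-methyl-3-[2-(triethylsilyloxy)-2-[2-methyl-3-(triethylsilyloxymethyl)oxiran-2-yl]ethyl]oxiran-2-yl]methanol (C9 alcohol, both cis-epoxides) | OC[C@]1(C)O[C@@H]1C[C@H](O[Si](CC)(CC)CC)[C@@]1(C)O[C@H]1CO[Si](CC)(CC)CC | intermediate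
12 | 2-methyl-3-[2-(triethylsilyloxy)-2-[2-methyl-3-(triethylsilyloxymethyl)oxiran-2-yl]ethyl]oxirane-2-carbaldehyde (C9 aldehyde) | O=C[C@]1(C)O[C@@H]1C[C@H](O[Si](CC)(CC)CC)[C@@]1(C)O[C@H]1CO[Si](CC)(CC)CC | intermediate
13 | (9S)-homoallylic alcohol: 1-[the oxiranyl unit of 12]but-3-en-1-ol (C9 carbinol, C8H2, C7H=CH2) | C=CC[C@H](O)[C@]1(C)O[C@@H]1C[C@H](O[Si](CC)(CC)CC)[C@@]1(C)O[C@H]1CO[Si](CC)(CC)CC | intermediate
14 | (9S)-4-methoxybenzyl ether of 13 | C=CC[C@H](OCc1ccc(OC)cc1)[C@]1(C)O[C@@H]1C[C@H](O[Si](CC)(CC)CC)[C@@]1(C)O[C@H]1CO[Si](CC)(CC)CC | intermediate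
15 | 3-chloro-2-methylprop-1-ene | C=C(C)CCl | starting material
16 | (7E)-allylic chloride: 14 with C7H=C11(C13H3)–C12H2Cl in place of the vinyl group (E drawn) | ClC/C(C)=C/C[C@H](OCc1ccc(OC)cc1)[C@]1(C)O[C@@H]1C[C@H](O[Si](CC)(CC)CC)[C@@]1(C)O[C@H]1CO[Si](CC)(CC)CC | intermediate
17 | C6 aldehyde: 16 with the CH2OSiEt3 group oxidised to CHO (cyclisation precursor) | O=C[C@@H]1O[C@]1(C)[C@@H](O[Si](CC)(CC)CC)C[C@H]1O[C@@]1(C)[C@@H](OCc1ccc(OC)cc1)C/C=C(\C)CCl | intermediate
18 | (E)-allylchromium dichloride from 17 (trivalent chromium on C12; not isolated) | O=C[C@@H]1O[C@]1(C)[C@@H](O[Si](CC)(CC)CC)C[C@H]1O[C@@]1(C)[C@@H](OCc1ccc(OC)cc1)C/C=C(\C)C[Cr](Cl)Cl | intermediate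
19 | (6S,7S,9S)-9-(4-methoxybenzyloxy)-3-(triethylsilyloxy)-1,10:4,5-diepoxygermacr-11-en-6-ol | C=C(C)[C@H]1[C@H](O)[C@@H]2O[C@]2(C)[C@@H](O[Si](CC)(CC)CC)C[C@H]2O[C@@]2(C)[C@@H](OCc2ccc(OC)cc2)C1 | intermediate
20 | (9S)-9-(4-methoxybenzyloxy)-1,10:4,5-diepoxygermacr-11-ene-3,6-diol | C=C(C)[C@H]1[C@H](O)[C@@H]2O[C@]2(C)[C@@H](O)C[C@H]2O[C@@]2(C)[C@@H](OCc2ccc(OC)cc2)C1 | intermediate
21 | angelic acid, (2Z)-2-methylbut-2-enoic acid | C/C=C(/C)C(=O)O | starting material
22 | (9S)-9-(4-methoxybenzyloxy)-1,10:4,5-diepoxygermacr-11-ene-3,6-diyl bis[(2Z)-2-methylbut-2-enoate] | C=C(C)[C@H]1[C@H](OC(=O)/C(C)=C\C)[C@@H]2O[C@]2(C)[C@@H](OC(=O)/C(C)=C\C)C[C@H]2O[C@@]2(C)[C@@H](OCc2ccc(OC)cc2)C1 | intermediate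
23 | (9S)-9-hydroxy-1,10:4,5-diepoxygermacr-11-ene-3,6-diyl bis[(2Z)-2-methylbut-2-enoate] | C=C(C)[C@H]1[C@H](OC(=O)/C(C)=C\C)[C@@H]2O[C@]2(C)[C@@H](OC(=O)/C(C)=C\C)C[C@H]2O[C@@]2(C)[C@@H](O)C1 | intermediate
24 | 9-oxo-1,10:4,5-diepoxygermacr-11-ene-3,6-diyl bis[(2Z)-2-methylbut-2-enoate] | C=C(C)[C@H]1[C@H](OC(=O)/C(C)=C\C)[C@@H]2O[C@]2(C)[C@@H](OC(=O)/C(C)=C\C)C[C@H]2O[C@@]2(C)C(=O)C1 | intermediate
25 | 9-(trimethylsilyloxy)-1,10:4,5-diepoxygermacra-8,11-diene-3,6-diyl bis[(2Z)-2-methylbut-2-enoate] (ring-cis enol ether drawn; not isolated) | C1[C@H]2O[C@@]2(C)/C(O[Si](C)(C)C)=C\[C@@H](C(C)=C)[C@H](OC(=O)/C(C)=C\C)[C@@H]2O[C@]2(C)[C@H]1OC(=O)/C(C)=C\C | intermediate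
26 | (8R)-8-bromo-9-oxo-1,10:4,5-diepoxygermacr-11-ene-3,6-diyl bis[(2Z)-2-methylbut-2-enoate] | C=C(C)[C@H]1[C@H](OC(=O)/C(C)=C\C)[C@@H]2O[C@]2(C)[C@@H](OC(=O)/C(C)=C\C)C[C@H]2O[C@@]2(C)C(=O)[C@@H]1Br | intermediate
27 | (1R,3S,4R,5S,6S,7S,8S,10R)-9-oxo-1,10:4,5-diepoxygermacr-11-ene-3,6,8-triyl tris[(2Z)-2-methylbut-2-enoate] | C=C(C)[C@H]1[C@H](OC(=O)/C(C)=C\C)[C@@H]2O[C@]2(C)[C@@H](OC(=O)/C(C)=C\C)C[C@H]2O[C@@]2(C)C(=O)[C@H]1OC(=O)/C(C)=C\C | target

**Step count and risks**

Total step count: 20. Longest linear sequence: 20 steps (1 → 27).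

The three steps most likely to fail:

- The ring closure (step 14) may lose material to intermolecular allylation (oligomerisation). Ring strain in the ten-membered transition state may also override the Felkin–Anh and chair preferences, giving poor facial selectivity at C6 and C7. The fallback changes the nucleophile from a reductively generated allylchromium species to a preformed allylboron reagent that needs no metal reductant and is homogeneous at true high dilution. Setting out from 16, zerovalent-palladium-catalysed borylation (Pd2(dba)3, bis(pinacolato)diboron, DMSO, 50 °C) would replace chloride by boron and give the allyl pinacolboronate F1. Swern oxidation of its primary triethylsilyl ether, as in the main route, would release the boronate aldehyde F2, which would not be isolated but warmed in dilute toluene so that it closes by intramolecular allylboration through the same chair arrangement to the cyclic borate ester F3. Mild hydrolysis with triethanolamine would then return the route to alcohol 19.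

- The bromination (step 19) may show reversed or poor facial selectivity, because the face of the ring enol ether that the electrophile takes is set by the conformation of the ten-membered ring and not by a rigid element. If the electrophile enters cis to the isopropenyl group, substitution with inversion would give the C8 epimer of the target. The fallback then installs the oxygen directly with retention. Setting out from 24, the potassium enolate (KN(SiMe3)2, THF, −78 °C) would be oxidised with 2-(phenylsulfonyl)-3-phenyloxaziridine. An oxidant entering on that same cis face would give the (8S)-8-hydroxy ketone F4, and Yamaguchi esterification with 21 under the conditions of step 16 would come back to the route at 27.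

- The displacement (step 20) may be overtaken by E2 loss of hydrogen bromide towards the C7=C8 enone, which is conjugated with the ketone and the isopropenyl group. The bromide may also lose its configuration through bromide exchange before substitution. The fallback avoids a free halide and a basic carboxylate. Setting out from 24, the same enolate oxidation, entering trans to the isopropenyl group as planned for bromine, would give the (8R)-8-hydroxy ketone F5. Mitsunobu esterification with 21 (PPh3, diisopropyl azodicarboxylate, toluene, 0 °C to 25 °C) would invert C8 under non-basic conditions and come back to the route at 27.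

Further compounds
F1 | step 14 | allyl pinacolboronate from 16 (Bpin in place of Cl on C12) | CC1(C)OB(C/C(C)=C/C[C@H](OCc2ccc(OC)cc2)[C@]2(C)O[C@@H]2C[C@H](O[Si](CC)(CC)CC)[C@@]2(C)O[C@H]2CO[Si](CC)(CC)CC)OC1(C)C
F2 | step 14 | boronate aldehyde (C6 aldehyde with C12–Bpin, not isolated) | O=C[C@@H]1O[C@]1(C)[C@@H](O[Si](CC)(CC)CC)C[C@H]1O[C@@]1(C)[C@@H](OCc1ccc(OC)cc1)C/C=C(\C)CB1OC(C)(C)C(C)(C)O1
F3 | step 14 | cyclic C6 pinacol borate ester of 19 | C=C(C)[C@H]1[C@H](OB2OC(C)(C)C(C)(C)O2)[C@@H]2O[C@]2(C)[C@@H](O[Si](CC)(CC)CC)C[C@H]2O[C@@]2(C)[C@@H](OCc2ccc(OC)cc2)C1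
F4 | step 19 | (8S)-8-hydroxy-9-oxo-1,10:4,5-diepoxygermacr-11-ene-3,6-diyl bis[(2Z)-2-methylbut-2-enoate] | C=C(C)[C@H]1[C@H](OC(=O)/C(C)=C\C)[C@@H]2O[C@]2(C)[C@@H](OC(=O)/C(C)=C\C)C[C@H]2O[C@@]2(C)C(=O)[C@H]1O
F5 | step 20 | (8R)-8-hydroxy-9-oxo-1,10:4,5-diepoxygermacr-11-ene-3,6-diyl bis[(2Z)-2-methylbut-2-enoate] | C=C(C)[C@H]1[C@H](OC(=O)/C(C)=C\C)[C@@H]2O[C@]2(C)[C@@H](OC(=O)/C(C)=C\C)C[C@H]2O[C@@]2(C)C(=O)[C@@H]1O
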